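Assumption: the SMILES is read literally, so both trisubstituted alkenes are Z (C2=C3 and C8=C9) and the stereocentres are 6S,7S,10S,11R,12S,14R; ansamycin numbering is used (C1 = amide carbonyl, C15 = benzylic CH2).

**Retrosynthetic overview**
1. The only ring made, the 19-membered lactam, is closed last by aryl C–N bond formation: visible-light nickel/photoredox N-arylation of a primary Z-enamide by an aryl bromide. Carbamate installation and desilylation follow.
2. The seco chain is joined at C7–C8 by chelation-controlled addition of a (Z)-alkenylmagnesium (C8–C15 plus arene) to an α-methoxy aldehyde (C1–C7).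
3. West half: C10/C11 come from (Z)-crotylboration of an α-methoxy aldehyde (C12 directs), C15–aryl from a photochemical nickel deoxygenative arylation, and C14 from lactone enolate methylation then kinetic protonation.
4. East half: Still–Gennari olefination sets the Z C2=C3 alkene.
5. One purchased lactone, (S)-5-(trityloxymethyl)butyrolactone (from L-glutamic acid), supplies both C12 and C6; every other stereocentre is relayed from these.

**Route**

Step 1
Reactants: 1 (S)-5-(trityloxymethyl)dihydrofuran-2(3H)-one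
Product: 3 (3R,5S)-3-methyl-5-(trityloxymethyl)dihydrofuran-2(3H)-one, via lithium enolate 2 (not isolated)
Conditions: LDA, THF, −78 °C; MeI, −78 °C
Reagents that add atoms: iodomethane, CI
Why: Substrate-controlled enolate alkylation in which the electrophile enters anti to the bulky trityloxymethyl group and gives the trans lactone, the precursor for the epimerisation in step 2.

Step 2
Reactants: 3 (3R,5S)-3-methyl-5-(trityloxymethyl)dihydrofuran-2(3H)-one
Product: 5 (3S,5S)-3-methyl-5-(trityloxymethyl)dihydrofuran-2(3H)-one, via lithium enolate 4 (not isolated)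
Conditions: LDA, THF, −78 °C; BHT, −78 °C; H2O
Reagents that add atoms: none
Why: Kinetic protonation of the enolate from the face anti to CH2OTr places the methyl cis to it, which sets the C14 methyl stereocentre relative to the purchased C12 centre.

Step 3
Reactants: 5 (3S,5S)-3-methyl-5-(trityloxymethyl)dihydrofuran-2(3H)-one
Product: 7 methyl (2S,4S)-4-methoxy-2-methyl-5-(trityloxy)pentanoate, via potassium hydroxy acid salt 6 (not isolated)
Conditions: KOH, MeOH/H2O, rt; evaporate; NaH, MeI, DMF, 0 °C to rt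
Reagents that add atoms: potassium hydroxide, [K+].[OH-]; iodomethane, CI
Why: Saponification opens the lactone and the alkoxide/carboxylate is exhaustively methylated (Williamson etherification plus carboxylate alkylation), the alkoxide being methylated faster than it can relactonise, with no stereocentre touched.

Step 4
Reactants: 7 methyl (2S,4S)-4-methoxy-2-methyl-5-(trityloxy)pentanoate
Product: 8 (2S,4S)-4-methoxy-2-methyl-5-(trityloxy)pentan-1-ol
Conditions: LiAlH4, THF, 0 °C
Reagents that add atoms: none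
Why: Hydride reduction of the ester gives the primary alcohol (C15) without epimerising the adjacent methyl centre.

Step 5
Reactants: 9 3,5-dibromophenol
Product: 10 (3,5-dibromophenoxy)triisopropylsilane
Conditions: TIPSCl, imidazole, DMF, rt
Reagents that add atoms: triisopropylsilyl chloride, CC(C)[Si](Cl)(C(C)C)C(C)C
Why: Silylation of the phenol gives a base-robust, fluoride-labile ether and leaves two equivalent C–Br bonds, one for C15 and one for nitrogen.

Step 6
Reactants: 8 (2S,4S)-4-methoxy-2-methyl-5-(trityloxy)pentan-1-ol; 10 (3,5-dibromophenoxy)triisopropylsilane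
Product: 12 {3-bromo-5-[(2R,4S)-4-methoxy-2-methyl-5-(trityloxy)pentyl]phenoxy}triisopropylsilane, via benzoxazoline adduct 11 (not isolated)
Conditions: 5,7-di-tert-butyl-3-phenylbenzoxazolium BF4, pyridine, MTBE, rt; then 10 (3 equiv), Ir(ppy)2(dtbbpy)PF6 (2 mol%), NiBr2(dtbbpy) (5 mol%), quinuclidine, DMA, 450 nm LEDs, rt
Reagents that add atoms: none
Why: Metallaphotoredox deoxygenative arylation, in which the oxidised alcohol adduct fragments to the primary C15 radical that nickel couples with one C–Br bond of 10 (used in excess so the second bromide survives), leaving the stereocentres untouched.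

Step 7
Reactants: 12 {3-bromo-5-[(2R,4S)-4-methoxy-2-methyl-5-(trityloxy)pentyl]phenoxy}triisopropylsilane
Product: 13 (2S,4R)-5-[3-bromo-5-(triisopropylsilyloxy)phenyl]-2-methoxy-4-methylpentan-1-ol
Conditions: TsOH·H2O (cat.), MeOH/CH2Cl2, rt
Reagents that add atoms: none
Why: Acid-catalysed methanolysis of the trityl ether proceeds through the trityl cation and spares the aryl TIPS ether and the methyl ether.

Step 8
Reactants: 13 (2S,4R)-5-[3-bromo-5-(triisopropylsilyloxy)phenyl]-2-methoxy-4-methylpentan-1-ol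
Product: 14 (2S,4R)-5-[3-bromo-5-(triisopropylsilyloxy)phenyl]-2-methoxy-4-methylpentanal
Conditions: Dess–Martin periodinane, NaHCO3, CH2Cl2, 0 °C to rt; used crude
Reagents that add atoms: none
Why: Buffered Dess–Martin oxidation gives the α-methoxy aldehyde without epimerising C12.

Step 9
Reactants: 14 (2S,4R)-5-[3-bromo-5-(triisopropylsilyloxy)phenyl]-2-methoxy-4-methylpentanal
Product: 15 (3S,4R,5S,7R)-8-[3-bromo-5-(triisopropylsilyloxy)phenyl]-5-methoxy-3,7-dimethyloct-1-en-4-ol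
Conditions: (Z)-crotylB(pin), 4 Å MS, toluene, rt, 48 h; triethanolamine work-up
Reagents that add atoms: (Z)-crotylboronic acid pinacol ester, C/C=C\CB1OC(C)(C)C(C)(C)O1
Why: Crotylboration through a closed chair transition state, where the Z boronate gives the 10,11-syn relationship and the α-methoxy centre directs Felkin–Anh/Cornforth attack to give 11,12-anti, so C10 and C11 are set by C12 with an achiral reagent.

Step 10
Reactants: 15 (3S,4R,5S,7R)-8-[3-bromo-5-(triisopropylsilyloxy)phenyl]-5-methoxy-3,7-dimethyloct-1-en-4-ol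
Product: 16 {3-bromo-5-[(2R,4S,5R,6S)-5-(tert-butyldimethylsilyloxy)-4-methoxy-2,6-dimethyloct-7-enyl]phenoxy}triisopropylsilane
Conditions: TBSOTf, 2,6-lutidine, CH2Cl2, −78 to 0 °C
Reagents that add atoms: tert-butyldimethylsilyl triflate, CC(C)(C)[Si](C)(C)OS(=O)(=O)C(F)(F)F
Why: Silylation of the hindered C11 alcohol with the reactive silyl triflate masks it so that only C7–OH is carbamoylated later.

Step 11
Reactants: 16 {3-bromo-5-[(2R,4S,5R,6S)-5-(tert-butyldimethylsilyloxy)-4-methoxy-2,6-dimethyloct-7-enyl]phenoxy}triisopropylsilane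
Product: 18 (2R,3R,4S,6R)-7-[3-bromo-5-(triisopropylsilyloxy)phenyl]-3-(tert-butyldimethylsilyloxy)-4-methoxy-2,6-dimethylheptanal, via ozonide 17 (not isolated)
Conditions: O3, CH2Cl2, −78 °C (indicator end point); PPh3, −78 °C to rt
Reagents that add atoms: ozone, [O-][O+]=O
Why: Ozonolysis with reductive work-up cleaves the terminal alkene to the C9 aldehyde under neutral conditions that do not epimerise C10.

Step 12
Reactants: 18 (2R,3R,4S,6R)-7-[3-bromo-5-(triisopropylsilyloxy)phenyl]-3-(tert-butyldimethylsilyloxy)-4-methoxy-2,6-dimethylheptanal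
Product: 19 {3-bromo-5-[(2R,4S,5R,6S,7Z)-5-(tert-butyldimethylsilyloxy)-8-iodo-4-methoxy-2,6-dimethylnon-7-enyl]phenoxy}triisopropylsilane
Conditions: [Ph3PEt]I, n-BuLi, THF, rt; I2, −78 °C; NaHMDS, −20 °C; then 18, −78 to −20 °C
Reagents that add atoms: ethyltriphenylphosphonium iodide, CC[P+](c1ccccc1)(c1ccccc1)c1ccccc1.[I-]; iodine, II
Why: Stork–Zhao-type Wittig olefination with the α-iodo ylide, whose kinetically favoured cis-oxaphosphetane gives the Z iodoalkene (iodine cis to the chain), the geometry needed at C8=C9.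

Step 13
Reactants: 1 (S)-5-(trityloxymethyl)dihydrofuran-2(3H)-one
Product: 21 methyl (S)-4-methoxy-5-(trityloxy)pentanoate, via potassium hydroxy acid salt 20 (not isolated)
Conditions: KOH, MeOH/H2O, rt; evaporate; NaH, MeI, DMF, 0 °C to rt
Reagents that add atoms: potassium hydroxide, [K+].[OH-]; iodomethane, CI
Why: The same saponification and exhaustive methylation as in step 3 turns the purchased stereocentre into the C6 methyl ether with retention.

Step 14
Reactants: 21 methyl (S)-4-methoxy-5-(trityloxy)pentanoate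
Product: 22 (S)-4-methoxy-5-(trityloxy)pentanal
Conditions: DIBAL-H, CH2Cl2, −78 °C; Rochelle salt
Reagents that add atoms: none
Why: Partial ester reduction, where the tetrahedral aluminium hemiacetal is stable at −78 °C and releases the C3 aldehyde only on work-up.

Step 15
Reactants: 22 (S)-4-methoxy-5-(trityloxy)pentanal
Product: 23 ethyl (2Z,6S)-6-methoxy-2-methyl-7-(trityloxy)hept-2-enoate
Conditions: (CF3CH2O)2P(O)CH(Me)CO2Et, KHMDS, 18-crown-6, THF, −78 °C
Reagents that add atoms: ethyl 2-[bis(2,2,2-trifluoroethoxy)phosphoryl]propanoate, CCOC(=O)C(C)P(=O)(OCC(F)(F)F)OCC(F)(F)F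
Why: Still–Gennari olefination, in which fast irreversible elimination from the electron-poor phosphonate adduct gives the Z (angelate-type) C2=C3 enoate.

Step 16
Reactants: 23 ethyl (2Z,6S)-6-methoxy-2-methyl-7-(trityloxy)hept-2-enoate
Product: 24 ethyl (2Z,6S)-7-hydroxy-6-methoxy-2-methylhept-2-enoate
Conditions: TsOH·H2O (cat.), MeOH/CH2Cl2, rt
Reagents that add atoms: none
Why: Acid-catalysed trityl methanolysis under conditions too mild for oxa-Michael closure or alkene isomerisation.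

Step 17
Reactants: 24 ethyl (2Z,6S)-7-hydroxy-6-methoxy-2-methylhept-2-enoate
Product: 25 ethyl (2Z,6S)-6-methoxy-2-methyl-7-oxohept-2-enoate
Conditions: Dess–Martin periodinane, NaHCO3, CH2Cl2, 0 °C; used at once
Reagents that add atoms: none
Why: Buffered Dess–Martin oxidation gives the configurationally labile α-methoxy aldehyde without epimerising C6.

Step 18
Reactants: 19 {3-bromo-5-[(2R,4S,5R,6S,7Z)-5-(tert-butyldimethylsilyloxy)-8-iodo-4-methoxy-2,6-dimethylnon-7-enyl]phenoxy}triisopropylsilane; 25 ethyl (2Z,6S)-6-methoxy-2-methyl-7-oxohept-2-enoate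
Product: 28 ethyl (2Z,6S,7S,8Z,10S,11R,12S,14R)-15-[3-bromo-5-(triisopropylsilyloxy)phenyl]-11-(tert-butyldimethylsilyloxy)-7-hydroxy-6,12-dimethoxy-2,8,10,14-tetramethylpentadeca-2,8-dienoate, via alkenyllithium 26 (not isolated), via alkenylmagnesium bromide 27 (not isolated)
Conditions: 19, n-BuLi (1.05 equiv), Et2O, −78 °C; MgBr2·OEt2; then 25 premixed with MgBr2·OEt2, CH2Cl2, −78 °C
Reagents that add atoms: none
Why: Iodine–lithium exchange (much faster at the alkenyl iodide than at the aryl bromide in ether at −78 °C), transmetalation and Cram-chelate 1,2-addition, where magnesium bridges the aldehyde and α-methoxy oxygens so the alkenyl group adds anti to the C6 chain and gives the 6,7-syn (7S) alcohol with the Z alkene retained.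

Step 19
Reactants: 28 ethyl (2Z,6S,7S,8Z,10S,11R,12S,14R)-15-[3-bromo-5-(triisopropylsilyloxy)phenyl]-11-(tert-butyldimethylsilyloxy)-7-hydroxy-6,12-dimethoxy-2,8,10,14-tetramethylpentadeca-2,8-dienoate
Product: 29 (2Z,6S,7S,8Z,10S,11R,12S,14R)-15-[3-bromo-5-(triisopropylsilyloxy)phenyl]-11-(tert-butyldimethylsilyloxy)-7-hydroxy-6,12-dimethoxy-2,8,10,14-tetramethylpentadeca-2,8-dienamide
Conditions: AlMe3, NH4Cl, toluene, 0 °C then 50 °C
Reagents that add atoms: ammonium chloride, [NH4+].[Cl-] (delivered as methylchloroaluminium amide, C[Al](Cl)N)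
Why: Weinreb-type aluminium amide aminolysis converts the hindered ester directly into the primary amide without aqueous base, so the aryl silyl ether and the Z alkene survive.

Step 20
Reactants: 29 (2Z,6S,7S,8Z,10S,11R,12S,14R)-15-[3-bromo-5-(triisopropylsilyloxy)phenyl]-11-(tert-butyldimethylsilyloxy)-7-hydroxy-6,12-dimethoxy-2,8,10,14-tetramethylpentadeca-2,8-dienamide
Product: 30 (2Z,8Z)-7-hydroxy-11-O-TBS-18-O-TIPS macrolactam (19-membered anilide)
Conditions: NiBr2·glyme (20 mol%), dtbbpy (20 mol%), Ir(ppy)2(dtbbpy)PF6 (2 mol%), tetramethylguanidine, MeCN/DMA, 2 mM (syringe pump), 450 nm LEDs, 30 °C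
Reagents that add atoms: none
Why: Proposed new method: intramolecular nickel/photoredox N-arylation of a primary Z-enamide by an unactivated aryl bromide to close a 19-membered lactam at high dilution — low-valent nickel inserts into the C–Br bond, the amide binds as its amidate after deprotonation by tetramethylguanidine, and the excited iridium complex (triplet energy near 49 kcal/mol, too low to sensitise Z-to-E isomerisation of either alkene) triggers C–N reductive elimination from the divalent aryl nickel amidate by oxidation to trivalent nickel or by energy transfer; the closest known reactions are the intermolecular nickel/photoredox N-arylation of sulfonamides, carbamates and amides with aryl bromides and the thermal copper-mediated Goldberg macrolactamisation of ansamycin seco-amides; no stereocentre is formed.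

Step 21
Reactants: 30 (2Z,8Z)-7-hydroxy-11-O-TBS-18-O-TIPS macrolactam (19-membered anilide)
Product: 32 (2Z,8Z)-7-O-carbamoyl-11-O-TBS-18-O-TIPS macrolactam, via trichloroacetyl carbamate 31 (not isolated)
Conditions: Cl3CC(O)NCO, CH2Cl2, 0 °C; then neutral Al2O3, rt
Reagents that add atoms: trichloroacetyl isocyanate, O=C=NC(=O)C(Cl)(Cl)Cl
Why: Carbamoylation of the only free hydroxyl (C7) with the acyl isocyanate, followed by hydrolysis of the trichloroacetyl group on alumina, gives the primary carbamate with retention at C7.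

Step 22
Reactants: 32 (2Z,8Z)-7-O-carbamoyl-11-O-TBS-18-O-TIPS macrolactam
Product: 33 (4Z,8S,9S,10Z,12S,13R,14S,16R)-13,20-dihydroxy-8,14-dimethoxy-4,10,12,16-tetramethyl-3-oxo-2-azabicyclo[16.3.1]docosa-1(22),4,10,18,20-pentaen-9-yl carbamate (target)
Conditions: HF·pyridine, pyridine, THF, 0 °C to rt
Reagents that add atoms: none
Why: Buffered fluoride desilylation removes both the aryl TIPS and the C11 TBS ethers and leaves the allylic carbamate, the methyl ethers and both Z alkenes intact.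

**Compound list**
1 | (S)-5-(trityloxymethyl)dihydrofuran-2(3H)-one (commercial, from L-glutamic acid) | O=C1CC[C@@H](COC(c2ccccc2)(c2ccccc2)c2ccccc2)O1 | starting material
2 | lithium enolate of 1 | [Li]OC1=CC[C@@H](COC(c2ccccc2)(c2ccccc2)c2ccccc2)O1 | intermediate
3 | (3R,5S)-3-methyl-5-(trityloxymethyl)dihydrofuran-2(3H)-one (trans) | O=C1[C@H](C)C[C@@H](COC(c2ccccc2)(c2ccccc2)c2ccccc2)O1 | intermediate
4 | lithium enolate of 3 | [Li]OC1=C(C)C[C@@H](COC(c2ccccc2)(c2ccccc2)c2ccccc2)O1 | intermediate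
5 | (3S,5S)-3-methyl-5-(trityloxymethyl)dihydrofuran-2(3H)-one (cis) | O=C1[C@@H](C)C[C@@H](COC(c2ccccc2)(c2ccccc2)c2ccccc2)O1 | intermediate
6 | potassium (2S,4S)-4-hydroxy-2-methyl-5-(trityloxy)pentanoate | O[C@H](COC(c1ccccc1)(c1ccccc1)c1ccccc1)C[C@H](C)C(=O)[O-].[K+] | intermediate
7 | methyl (2S,4S)-4-methoxy-2-methyl-5-(trityloxy)pentanoate | CO[C@H](COC(c1ccccc1)(c1ccccc1)c1ccccc1)C[C@H](C)C(=O)OC | intermediate
8 | (2S,4S)-4-methoxy-2-methyl-5-(trityloxy)pentan-1-ol | CO[C@H](COC(c1ccccc1)(c1ccccc1)c1ccccc1)C[C@H](C)CO | intermediate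
9 | 3,5-dibromophenol | Oc1cc(Br)cc(Br)c1 | starting material
10 | (3,5-dibromophenoxy)triisopropylsilane | CC(C)[Si](Oc1cc(Br)cc(Br)c1)(C(C)C)C(C)C | intermediate
11 | 5,7-di-tert-butyl-2-[(2S,4S)-4-methoxy-2-methyl-5-(trityloxy)pentyloxy]-3-phenyl-2,3-dihydrobenzoxazole (acetal carbon unassigned) | CO[C@H](COC(c1ccccc1)(c1ccccc1)c1ccccc1)C[C@H](C)COC1Oc2c(C(C)(C)C)cc(C(C)(C)C)cc2N1c1ccccc1 | intermediate
12 | {3-bromo-5-[(2R,4S)-4-methoxy-2-methyl-5-(trityloxy)pentyl]phenoxy}triisopropylsilane | CO[C@H](COC(c1ccccc1)(c1ccccc1)c1ccccc1)C[C@H](C)Cc1cc(Br)cc(O[Si](C(C)C)(C(C)C)C(C)C)c1 | intermediate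
13 | (2S,4R)-5-[3-bromo-5-(triisopropylsilyloxy)phenyl]-2-methoxy-4-methylpentan-1-ol | CO[C@H](CO)C[C@H](C)Cc1cc(Br)cc(O[Si](C(C)C)(C(C)C)C(C)C)c1 | intermediate
14 | (2S,4R)-5-[3-bromo-5-(triisopropylsilyloxy)phenyl]-2-methoxy-4-methylpentanal | CO[C@H](C=O)C[C@H](C)Cc1cc(Br)cc(O[Si](C(C)C)(C(C)C)C(C)C)c1 | intermediate
15 | (3S,4R,5S,7R)-8-[3-bromo-5-(triisopropylsilyloxy)phenyl]-5-methoxy-3,7-dimethyloct-1-en-4-ol | C=C[C@H](C)[C@@H](O)[C@@H](OC)C[C@H](C)Cc1cc(Br)cc(O[Si](C(C)C)(C(C)C)C(C)C)c1 | intermediate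
16 | {3-bromo-5-[(2R,4S,5R,6S)-5-(tert-butyldimethylsilyloxy)-4-methoxy-2,6-dimethyloct-7-enyl]phenoxy}triisopropylsilane | C=C[C@H](C)[C@@H](O[Si](C)(C)C(C)(C)C)[C@@H](OC)C[C@H](C)Cc1cc(Br)cc(O[Si](C(C)C)(C(C)C)C(C)C)c1 | intermediate
17 | ozonide of 16 (3-substituted 1,2,4-trioxolane, ring carbon unassigned) | C1OOC(O1)[C@H](C)[C@@H](O[Si](C)(C)C(C)(C)C)[C@@H](OC)C[C@H](C)Cc1cc(Br)cc(O[Si](C(C)C)(C(C)C)C(C)C)c1 | intermediate
18 | (2R,3R,4S,6R)-7-[3-bromo-5-(triisopropylsilyloxy)phenyl]-3-(tert-butyldimethylsilyloxy)-4-methoxy-2,6-dimethylheptanal | O=C[C@H](C)[C@@H](O[Si](C)(C)C(C)(C)C)[C@@H](OC)C[C@H](C)Cc1cc(Br)cc(O[Si](C(C)C)(C(C)C)C(C)C)c1 | intermediate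
19 | {3-bromo-5-[(2R,4S,5R,6S,7Z)-5-(tert-butyldimethylsilyloxy)-8-iodo-4-methoxy-2,6-dimethylnon-7-enyl]phenoxy}triisopropylsilane | I/C(C)=C\[C@H](C)[C@@H](O[Si](C)(C)C(C)(C)C)[C@@H](OC)C[C@H](C)Cc1cc(Br)cc(O[Si](C(C)C)(C(C)C)C(C)C)c1 | intermediate
20 | potassium (S)-4-hydroxy-5-(trityloxy)pentanoate | [K+].[O-]C(=O)CC[C@H](O)COC(c1ccccc1)(c1ccccc1)c1ccccc1 | intermediate
21 | methyl (S)-4-methoxy-5-(trityloxy)pentanoate | COC(=O)CC[C@H](OC)COC(c1ccccc1)(c1ccccc1)c1ccccc1 | intermediate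
22 | (S)-4-methoxy-5-(trityloxy)pentanal | O=CCC[C@H](OC)COC(c1ccccc1)(c1ccccc1)c1ccccc1 | intermediate
23 | ethyl (2Z,6S)-6-methoxy-2-methyl-7-(trityloxy)hept-2-enoate | CCOC(=O)/C(C)=C\CC[C@H](OC)COC(c1ccccc1)(c1ccccc1)c1ccccc1 | intermediate
24 | ethyl (2Z,6S)-7-hydroxy-6-methoxy-2-methylhept-2-enoate | CCOC(=O)/C(C)=C\CC[C@H](OC)CO | intermediate
25 | ethyl (2Z,6S)-6-methoxy-2-methyl-7-oxohept-2-enoate | CCOC(=O)/C(C)=C\CC[C@H](OC)C=O | intermediate
26 | (Z)-alkenyllithium from 19 (lithium in place of iodine) | [Li]/C(C)=C\[C@H](C)[C@@H](O[Si](C)(C)C(C)(C)C)[C@@H](OC)C[C@H](C)Cc1cc(Br)cc(O[Si](C(C)C)(C(C)C)C(C)C)c1 | intermediate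
27 | (Z)-alkenylmagnesium bromide from 26 | Br[Mg]/C(C)=C\[C@H](C)[C@@H](O[Si](C)(C)C(C)(C)C)[C@@H](OC)C[C@H](C)Cc1cc(Br)cc(O[Si](C(C)C)(C(C)C)C(C)C)c1 | intermediate
28 | ethyl (2Z,6S,7S,8Z,10S,11R,12S,14R)-15-[3-bromo-5-(triisopropylsilyloxy)phenyl]-11-(tert-butyldimethylsilyloxy)-7-hydroxy-6,12-dimethoxy-2,8,10,14-tetramethylpentadeca-2,8-dienoate | CCOC(=O)/C(C)=C\CC[C@H](OC)[C@@H](O)/C(C)=C\[C@H](C)[C@@H](O[Si](C)(C)C(C)(C)C)[C@@H](OC)C[C@H](C)Cc1cc(Br)cc(O[Si](C(C)C)(C(C)C)C(C)C)c1 | intermediate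
29 | (2Z,6S,7S,8Z,10S,11R,12S,14R)-15-[3-bromo-5-(triisopropylsilyloxy)phenyl]-11-(tert-butyldimethylsilyloxy)-7-hydroxy-6,12-dimethoxy-2,8,10,14-tetramethylpentadeca-2,8-dienamide | NC(=O)/C(C)=C\CC[C@H](OC)[C@@H](O)/C(C)=C\[C@H](C)[C@@H](O[Si](C)(C)C(C)(C)C)[C@@H](OC)C[C@H](C)Cc1cc(Br)cc(O[Si](C(C)C)(C(C)C)C(C)C)c1 | intermediate
30 | (2Z,8Z)-macrolactam with free C7–OH, C11–OTBS and aryl OTIPS | CO[C@H]1C[C@H](C)Cc2cc(O[Si](C(C)C)(C(C)C)C(C)C)cc(c2)NC(=O)/C(C)=C\CC[C@H](OC)[C@@H](O)/C(C)=C\[C@H](C)[C@H]1O[Si](C)(C)C(C)(C)C | intermediate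
31 | C7 N-trichloroacetyl carbamate of 30 | CO[C@H]1C[C@H](C)Cc2cc(O[Si](C(C)C)(C(C)C)C(C)C)cc(c2)NC(=O)/C(C)=C\CC[C@H](OC)[C@@H](OC(=O)NC(=O)C(Cl)(Cl)Cl)/C(C)=C\[C@H](C)[C@H]1O[Si](C)(C)C(C)(C)C | intermediate
32 | C7 carbamate with C11–OTBS and aryl OTIPS | CO[C@H]1C[C@H](C)Cc2cc(O[Si](C(C)C)(C(C)C)C(C)C)cc(c2)NC(=O)/C(C)=C\CC[C@H](OC)[C@@H](OC(N)=O)/C(C)=C\[C@H](C)[C@H]1O[Si](C)(C)C(C)(C)C | intermediate
33 | (4Z,8S,9S,10Z,12S,13R,14S,16R)-13,20-dihydroxy-8,14-dimethoxy-4,10,12,16-tetramethyl-3-oxo-2-azabicyclo[16.3.1]docosa-1(22),4,10,18,20-pentaen-9-yl carbamate | CO[C@H]1C[C@H](C)Cc2cc(O)cc(c2)NC(=O)/C(C)=C\CC[C@H](OC)[C@@H](OC(N)=O)/C(C)=C\[C@H](C)[C@H]1O | target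

**Step count and risks**

Total steps: 22. Longest linear sequence: 16 (steps 1–4, 6–12, 18–22, from lactone 1).

Step 20 (proposed new photochemical macrolactamisation) is the most likely to fail, through oligomerisation, protodebromination or competing O-arylation by the free C7 hydroxyl. The fallback uses known chemistry and forms the acyl C–N bond instead of the aryl C–N bond; it sets out from 28 and comes back at 30. Palladium-catalysed amination of the aryl bromide with benzophenone imine (Pd2(dba)3, Xantphos, Cs2CO3, toluene, 90 °C) gives the N-aryl benzophenone imine of the seco ester F5. Hydroxylamine hydrochloride and NaOAc in MeOH release the seco aniline ethyl ester F6. Me3SnOH in 1,2-dichloroethane at 70 °C gives the seco amino acid F7. Macrolactamisation of this (BOP-Cl, iPr2NEt, toluene, high dilution, 85 °C) gives 30.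

Step 18 (fragment union) can fail through incomplete selectivity of the iodine–lithium exchange over the aryl bromide or through poor chelation control at C7. The fallback sets out from 19 and 25 and comes back at 28. A Nozaki–Hiyama–Kishi coupling (CrCl2, catalytic NiCl2, DMSO, rt), which leaves the aryl bromide alone, gives the C7-epimeric allylic alcohol mixture F3. Dess–Martin oxidation gives the C7 enone F4. Non-chelating Felkin–Anh 1,2-reduction with K-Selectride in THF at −78 °C then gives the 6,7-syn alcohol 28.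

Step 6 (deoxygenative arylation with the alcohol as limiting partner and a dibromoarene) can fail through low radical generation or double arylation. The fallback replaces the photochemical radical coupling by a two-electron organozinc coupling; it sets out from 8 and comes back at 12. An Appel reaction (CBr4, PPh3, CH2Cl2) gives (2S,4S)-5-bromo-2-methoxy-4-methylpentyl trityl ether F1. Zinc dust and LiCl in THF at 50 °C give [(2S,4S)-4-methoxy-2-methyl-5-(trityloxy)pentyl]zinc bromide F2. Negishi coupling with excess 10 (Pd(OAc)2, SPhos, THF, rt) gives 12.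

**Further compounds**
F1 | step 6 | (2S,4S)-5-bromo-2-methoxy-4-methylpentyl trityl ether | CO[C@H](COC(c1ccccc1)(c1ccccc1)c1ccccc1)C[C@H](C)CBr
F2 | step 6 | [(2S,4S)-4-methoxy-2-methyl-5-(trityloxy)pentyl]zinc bromide | CO[C@H](COC(c1ccccc1)(c1ccccc1)c1ccccc1)C[C@H](C)C[Zn]Br
F3 | step 18 | C7-epimeric allylic alcohol mixture (28 and its 7R epimer) | CCOC(=O)/C(C)=C\CC[C@H](OC)C(O)/C(C)=C\[C@H](C)[C@@H](O[Si](C)(C)C(C)(C)C)[C@@H](OC)C[C@H](C)Cc1cc(Br)cc(O[Si](C(C)C)(C(C)C)C(C)C)c1
F4 | step 18 | C7 enone, ethyl (2Z,6S,8Z,10S,11R,12S,14R)-15-[3-bromo-5-(triisopropylsilyloxy)phenyl]-11-(tert-butyldimethylsilyloxy)-6,12-dimethoxy-2,8,10,14-tetramethyl-7-oxopentadeca-2,8-dienoate | CCOC(=O)/C(C)=C\CC[C@H](OC)C(=O)/C(C)=C\[C@H](C)[C@@H](O[Si](C)(C)C(C)(C)C)[C@@H](OC)C[C@H](C)Cc1cc(Br)cc(O[Si](C(C)C)(C(C)C)C(C)C)c1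
F5 | step 20 | N-aryl benzophenone imine of the seco ester | CCOC(=O)/C(C)=C\CC[C@H](OC)[C@@H](O)/C(C)=C\[C@H](C)[C@@H](O[Si](C)(C)C(C)(C)C)[C@@H](OC)C[C@H](C)Cc1cc(N=C(c2ccccc2)c2ccccc2)cc(O[Si](C(C)C)(C(C)C)C(C)C)c1
F6 | step 20 | seco aniline ethyl ester | CCOC(=O)/C(C)=C\CC[C@H](OC)[C@@H](O)/C(C)=C\[C@H](C)[C@@H](O[Si](C)(C)C(C)(C)C)[C@@H](OC)C[C@H](C)Cc1cc(N)cc(O[Si](C(C)C)(C(C)C)C(C)C)c1
F7 | step 20 | seco amino acid | OC(=O)/C(C)=C\CC[C@H](OC)[C@@H](O)/C(C)=C\[C@H](C)[C@@H](O[Si](C)(C)C(C)(C)C)[C@@H](OC)C[C@H](C)Cc1cc(N)cc(O[Si](C(C)C)(C(C)C)C(C)C)c1
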